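**Assumption:** ent-kaurane atom numbering is used for locants (C4, C5, … C20). The C6 methyl acetal of the target is taken to be the thermodynamic exo-OMe anomer, so any anomeric mixture converges under CSA/MeOH.

## Retrosynthetic overview

1. Ring D last: 5-exo α-keto radical cyclisation C16→C13 on chloro-ketone **16** (the C16 methyl is epimerisable and exo-Me is the stable epimer).
2. Ring C, C8 and C9: face-selective Diels–Alder of buta-1,3-diene onto the doubly activated spiro-dihydropyranone **14**.
3. Spiro-δ-lactone and C10: Ti(III) epoxide/acrylate radical coupling–lactonisation on epoxide **9**, then C8 acylation and dehydrogenation.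
4. Ring A and the THF acetal: all seven carbons of **2** come from 3-methoxybenzyl alcohol by Birch dearomatisation; C4 by Cu-catalysed asymmetric conjugate methylation; C5/C6 by orthoformate Mukaiyama reaction and acetalisation.
5. Ring order: A (from the arene) → acetal ring → spiro-lactone → C → D.

## Forward route

**Step 1**
Reactants: **1** 3-methoxybenzyl alcohol
Product: **2** 3-(hydroxymethyl)cyclohex-2-en-1-one
Conditions: Li, NH3(l)/THF, t-BuOH, −78 → −33 °C; then 1 M HCl, THF, rt
Reagents that add atoms: water, O
Why: Birch reduction of the anisole ring (the benzylic alkoxide resists C–O cleavage) gives the 1-methoxy-1,4-diene, and acid hydrolysis with conjugation gives the 3-substituted enone; no stereocentre is formed.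

**Step 2**
Reactants: **2**
Product: **3** 3-{[(tert-butyldimethylsilyl)oxy]methyl}cyclohex-2-en-1-one
Conditions: TBSCl, imidazole, DMF, rt
Reagents that add atoms: TBSCl, CC(C)(C)[Si](C)(C)Cl
Why: Standard silylation of the primary alcohol so that the free OH does not interfere with the organoaluminium/copper step.

**Step 3**
Reactants: **3**; **4** trimethylaluminium
Product: **5** (R)-tert-butyldimethyl{[1-methyl-3-(trimethylsilyloxy)cyclohex-2-en-1-yl]methoxy}silane
Conditions: CuTC (2 mol %), chiral phosphoramidite/SimplePhos ligand (4 mol %), Et2O, −30 °C; then TMSOTf, −30 → 0 °C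
Reagents that add atoms: Me3Al, C[Al](C)C; TMSOTf, C[Si](C)(C)OS(=O)(=O)C(F)(F)F
Why: Alexakis-type Cu-catalysed asymmetric conjugate addition of Me3Al to a β,β-disubstituted enone creates the C4 quaternary centre (ligand antipode chosen for 4R), and the aluminium enolate is trapped regiospecifically as the C10=C5 silyl enol ether.

**Step 4**
Reactants: **5**; **6** trimethyl orthoformate
Product: **7** (1S,3aR,7aS)-1-methoxy-3a-methylhexahydroisobenzofuran-7(1H)-one (cis-fused keto acetal; C4 R, C5 S, C6 S, C10 ketone)
Conditions: TMSOTf (10 mol %), CH2Cl2, −78 °C; then MeOH, CSA, rt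
Reagents that add atoms: HC(OMe)3, COC(OC)OC; methanol, CO
Why: Mukaiyama-type (Noyori) alkylation of the silyl enol ether by the dimethoxycarbenium ion puts C6 on C5; acidic methanol then removes the TBS group and closes the five-membered methyl acetal, with C5 (α to the ketone) and C6 equilibrating to the cis-fused, exo-OMe isomer.

**Step 5**
Reactants: **7**; **8** trimethylsulfonium iodide
Product: **9** spiro-epoxide (4R,5R,6S)-1-methoxy-3a-methylhexahydrospiro[isobenzofuran-7,2′-oxirane] (C10 epimers, both used)
Conditions: n-BuLi, THF, −10 °C → rt
Reagents that add atoms: Me3S⁺ I⁻, C[S+](C)C.[I-] (supplies C20)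
Why: Corey–Chaykovsky methylene transfer to the ketone; the epoxide configuration is irrelevant because C10 becomes a planar radical in the next step.

**Step 6**
Reactants: **9**; **10** 2,2,2-trifluoroethyl acrylate
Product: **11** spiro-δ-lactone (4R,5R,6S,10R), C8H2–C9H2
Conditions: Cp2TiCl2, Zn, 2,4,6-collidine·HCl, THF, rt
Reagents that add atoms: 2,2,2-trifluoroethyl acrylate, C=CC(=O)OCC(F)(F)F (supplies C7, C8, C9)
Why: Ti(III) reductive epoxide opening (Nugent–RajanBabu) gives the tertiary C10 radical, which undergoes Giese addition to the acrylate on the face opposite the axial C19 and the C6 substituent (C9 trans to C6), and the titanium alkoxide lactonises onto the activated ester, as in Reisman's spirolactone synthesis.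

**Step 7**
Reactants: **11**; **12** 2-chloropropanoyl chloride
Product: **13** 8-(2-chloropropanoyl) β-keto lactone (C8/C16 epimers and enol)
Conditions: LiHMDS (2.1 equiv), THF, −78 °C; then **12**; AcOH quench at −78 °C
Reagents that add atoms: 2-chloropropanoyl chloride, CC(Cl)C(=O)Cl (supplies C15, C16, C17)
Why: Claisen-type C-acylation of the lactone enolate (C8 is the only enolisable position); the cold acidic quench avoids O-alkylation of the product enolate by the α-chloride.

**Step 8**
Reactants: **13**
Product: **14** 3-acyl-5,6-dihydro-2H-pyran-2-one dienophile (C8=C9; 4R,5R,6S,10R)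
Conditions: PhSeCl, CH2Cl2, 0 °C (no amine base); then 30 % H2O2, 0 °C
Reagents that add atoms: none
Why: α-Selenenylation of the 1,3-dicarbonyl at C8 followed by selenoxide syn-elimination, which can only involve a C9–H, gives the alkylidene β-keto lactone.

**Step 9**
Reactants: **14**; **15** buta-1,3-diene
Product: **16** cis-fused cyclohexene adduct (4R,5R,6S,8S,9S,10R; C12=C13; C16 epimers)
Conditions: butadiene (10 equiv), ZnCl2 (1 equiv), CH2Cl2, −20 °C → rt, sealed tube
Reagents that add atoms: buta-1,3-diene, C=CC=C (supplies C11–C14)
Why: Lewis-acid Diels–Alder of a chelated 2-acyl enoate (Liu-type dienophile); the diene adds suprafacially to C8=C9 anti to the bulkier C5 branch of the spiro C10 (on the C1 face), which sets C9–H and the quaternary C8 with C14/C11 cis and the acyl group on the C5/H9 face.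

**Step 10**
Reactants: **16**
Product: **17** ludongnin H
Conditions: Bu3SnH, AIBN, PhH, 80 °C (syringe pump); then DBU (cat.), CH2Cl2, rt
Reagents that add atoms: none
Why: Chlorine abstraction gives the C16 α-keto radical, which cyclises 5-exo-trig onto C13 of the C12=C13 alkene (bridging forces C13–C16 cis to C15, the C12 radical is reduced by Bu3SnH); DBU then equilibrates the enolisable C16 to the less hindered exo-methyl (16S) epimer.

## Compound list

1 | 3-methoxybenzyl alcohol | COc1cccc(CO)c1 | starting material
2 | 3-(hydroxymethyl)cyclohex-2-en-1-one | O=C1C=C(CO)CCC1 | intermediate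
3 | 3-{[(tert-butyldimethylsilyl)oxy]methyl}cyclohex-2-en-1-one | CC(C)(C)[Si](C)(C)OCC1=CC(=O)CCC1 | intermediate
4 | trimethylaluminium | C[Al](C)C | starting material
5 | (R)-TBS ether / TMS enol ether | CC(C)(C)[Si](C)(C)OC[C@]1(C)CCCC(O[Si](C)(C)C)=C1 | intermediate
6 | trimethyl orthoformate | COC(OC)OC | starting material
7 | cis-fused keto acetal (C10 ketone) | CO[C@H]1OC[C@]2(C)CCCC(=O)[C@H]12 | intermediate
8 | trimethylsulfonium iodide | C[S+](C)C.[I-] | starting material
9 | spiro-epoxide (C10 epimers) | CO[C@H]1OC[C@]2(C)CCCC3(CO3)[C@H]12 | intermediate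
10 | 2,2,2-trifluoroethyl acrylate | C=CC(=O)OCC(F)(F)F | starting material
11 | spiro-δ-lactone | CO[C@H]1OC[C@]2(C)CCC[C@]3(COC(=O)CC3)[C@H]12 | intermediate
12 | 2-chloropropanoyl chloride | CC(Cl)C(=O)Cl | starting material
13 | 8-(2-chloropropanoyl) β-keto lactone | CO[C@H]1OC[C@]2(C)CCC[C@]3(COC(=O)C(C(=O)C(C)Cl)C3)[C@H]12 | intermediate
14 | alkylidene β-keto lactone dienophile | CO[C@H]1OC[C@]2(C)CCC[C@]3(COC(=O)C(C(=O)C(C)Cl)=C3)[C@H]12 | intermediate
15 | buta-1,3-diene | C=CC=C | starting material
16 | Diels–Alder adduct | CO[C@H]1OC[C@]2(C)CCC[C@]3(COC(=O)[C@]4(CC=CC[C@H]43)C(=O)C(C)Cl)[C@H]12 | intermediate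
17 | ludongnin H | CO[C@H]1OC[C@]2(C)CCC[C@]3(COC(=O)[C@@]45C[C@@H](CC[C@H]43)[C@H](C)C5=O)[C@H]12 | target

## Summary

Total steps: 10. Longest linear sequence: 10 (fully linear from **1**).

Steps most likely to fail, each with a fallback that changes the approach:

- **Step 9 (Diels–Alder).** The β-carbon is neopentyl, the acetal is Lewis-acid sensitive, and the facial selectivity is predicted rather than known. Fallback: carry out the cycloaddition on the unacylated α,β-unsaturated lactone (dehydrogenate **11** directly; butadiene under high pressure), then make the C8 quaternary centre by acylating the cis-fused lactone enolate from its convex face (anti to C10).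
- **Step 10 (radical cyclisation).** 6-endo closure to the bicyclo[2.2.2] isomer or simple dechlorination could compete. Fallback: convert the C15 ketone to its silyl enol ether and close ring D by Pd(OAc)2-mediated cycloalkenylation (Toyota), then hydrogenate the resulting alkene.
- **Step 3 (asymmetric conjugate methylation).** Enantioselectivity and enolate trapping are untested with the CH2OTBS substituent. Fallback: reverse the roles, i.e. Cu/NHC-catalysed asymmetric addition of a (dimethylphenylsilyl)methyl Grignard to 3-methylcyclohex-2-enone, the same orthoformate trapping, and Tamao–Fleming oxidation to reveal the C19 alcohol.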